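## Retrosynthetic overview

1. Target 14 ⇒ angular bis-coumarin 6 + 2 isopropyl nucleophiles (7) + 2 dimethylketene dimer (8). Each trione ring is built from lactone C2/C3 plus the four ring carbons of 8; the two lactone C–O bonds end up as phenols, and the two iPr additions set both (R) centres.
2. 6 ⇒ aryl hexanoate 5 (Fries) ⇒ bis-coumarin 3 + hexanoyl chloride 4.
3. 3 ⇒ phloroglucinol 1 + 2 ethyl propiolate 2 (double annulation).
4. Ring order: the aromatic ring is bought; the two α-pyranone rings form together in step 1 (temporary); the two cyclohexanetrione rings form together in step 3 while both pyranones open.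

The rev-Josiphos ligand is used as the enantiomer that delivers iPr to the Si face of C4 and C10 (the face that gives R,R in 14). This sense must be confirmed on the first run. The target is drawn in the enol tautomer of the given SMILES.

## Route

Step 1
Reactants: 1 phloroglucinol; 2 ethyl propiolate (2.3 equiv)
Product: 3 5-hydroxy-2H,8H-pyrano[2,3-f]chromene-2,8-dione
Conditions: ZnCl2 (1.5 equiv), 1,4-dioxane, 100 °C
Reagents that add atoms: ethyl propiolate (2), CCOC(=O)C#C
Why: von Pechmann-type coumarin synthesis (ZnCl2-promoted hydroarylation of the propiolate by the electron-rich ring, then lactonisation) run twice in one pot; two of the three possible second closures give the angular bis-lactone 3, which has no stereocentre.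

Step 2
Reactants: 3 5-hydroxy-2H,8H-pyrano[2,3-f]chromene-2,8-dione; 4 hexanoyl chloride (1.2 equiv)
Product: 6 6-hexanoyl-5-hydroxy-2H,8H-pyrano[2,3-f]chromene-2,8-dione, via aryl hexanoate 5 (not isolated)
Conditions: AlCl3 (4 equiv), PhNO2, 25 → 130 °C; aq. HCl
Reagents that add atoms: hexanoyl chloride (4), CCCCCC(Cl)=O
Why: O-acylation followed by Fries rearrangement (the classical route to o-acyl hydroxycoumarins); C6 is the only free ring position and is ortho to the ester oxygen, so the acyl group can only arrive there; no stereocentre is involved.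

Step 3
Reactants: 6 6-hexanoyl-5-hydroxy-2H,8H-pyrano[2,3-f]chromene-2,8-dione; 7 isopropylmagnesium bromide; 8 2,2,4,4-tetramethylcyclobutane-1,3-dione
Product: 14 myrtucommulone F, via silyl ether 9 (not isolated), via bis-enolate 10 (not isolated), via bis-aldolate 11 (not isolated), via ring-opened bis-enolate 12 (not isolated), via O-silyl myrtucommulone F 13 (not isolated)
Conditions: (i) (Me3Si)2NH, cat. Me3SiCl, PhMe, 80 °C, evaporate; (ii) CuBr·SMe2 (10 mol%), the appropriate enantiomer of rev-Josiphos (12 mol%), 7 (2.4 equiv, slow addition), t-BuOMe, –75 °C; (iii) 8 (2.4 equiv), –75 → 0 °C; (iv) KHMDS (2.2 equiv), THF, 0 → 23 °C; (v) 1 M HCl, 0 °C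
Reagents that add atoms: isopropylmagnesium bromide (7), CC(C)[Mg]Br; 2,2,4,4-tetramethylcyclobutane-1,3-dione (8), CC1(C)C(=O)C(C)(C)C1=O
Why: Proposed new method: Cu/ferrocenyl-diphosphine-catalysed asymmetric conjugate addition of a Grignard reagent to a coumarin (known reaction type) puts iPr on the Si face of C4 and of C10 and so sets both (R) centres under catalyst control; each magnesium lactone enolate is then trapped by the strained, non-enolisable dione 8 (aldol addition, then strain-driven retro-aldol opening of the cyclobutanone, the way 8 is known to acylate alkoxides and amines), and the tertiary enolate released closes onto the aryl-ester carbonyl with loss of phenoxide (Dieckmann condensation; KHMDS re-forms that enolate if the acidic C3–H has quenched it, or the β-keto aryl ester enolate closes via E1cB acylketene), so each lactone becomes a cyclohexane-1,3,5-trione whose enolate is the thermodynamic sink; making the enolate by conjugate addition instead of deprotonation keeps the hexanoyl α-CH2 out of play, and the transient silyl ether stops a phenoxide from deactivating the two Michael acceptors; closest known reactions are tandem asymmetric conjugate addition–enolate trapping and base-induced ring-opening acylation by 2,2,4,4-tetramethylcyclobutane-1,3-dione.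

## Compound list

1 | phloroglucinol (benzene-1,3,5-triol) | Oc1cc(O)cc(O)c1 | starting material
2 | ethyl propiolate (ethyl prop-2-ynoate) | CCOC(=O)C#C | starting material
3 | 5-hydroxy-2H,8H-pyrano[2,3-f]chromene-2,8-dione (angular bis-coumarin) | Oc1cc2OC(=O)C=Cc2c2OC(=O)C=Cc12 | intermediate
4 | hexanoyl chloride | CCCCCC(Cl)=O | starting material
5 | 2,8-dioxo-2H,8H-pyrano[2,3-f]chromen-5-yl hexanoate | CCCCCC(=O)Oc1cc2OC(=O)C=Cc2c2OC(=O)C=Cc12 | intermediate
6 | 6-hexanoyl-5-hydroxy-2H,8H-pyrano[2,3-f]chromene-2,8-dione | CCCCCC(=O)c1c(O)c2C=CC(=O)Oc2c2C=CC(=O)Oc12 | intermediate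
7 | isopropylmagnesium bromide | CC(C)[Mg]Br | starting material
8 | 2,2,4,4-tetramethylcyclobutane-1,3-dione (dimethylketene dimer) | CC1(C)C(=O)C(C)(C)C1=O | starting material
9 | 6-hexanoyl-5-(trimethylsilyloxy)-2H,8H-pyrano[2,3-f]chromene-2,8-dione | CCCCCC(=O)c1c(O[Si](C)(C)C)c2C=CC(=O)Oc2c2C=CC(=O)Oc12 | intermediate
10 | (4S,10S)-2,8-bis(bromomagnesiooxy)-6-hexanoyl-4,10-di(propan-2-yl)-5-(trimethylsilyloxy)-4H,10H-pyrano[2,3-f]chromene (bis-magnesium enolate; iPr on the Si face of C4 and C10; the label S here is the same spatial arrangement as R in 14) | CCCCCC(=O)c1c(O[Si](C)(C)C)c2[C@@H](C(C)C)C=C(O[Mg]Br)Oc2c2[C@@H](C(C)C)C=C(O[Mg]Br)Oc12 | intermediate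
11 | (3R,4S,9R,10S)-3,9-bis[1-(bromomagnesiooxy)-2,2,4,4-tetramethyl-3-oxocyclobutyl]-6-hexanoyl-4,10-di(propan-2-yl)-5-(trimethylsilyloxy)-3,4,9,10-tetrahydro-2H,8H-pyrano[2,3-f]chromene-2,8-dione (bis-aldolate; 3,4-trans and 9,10-trans assumed) | CCCCCC(=O)c1c(O[Si](C)(C)C)c2[C@@H](C(C)C)[C@H](C3(O[Mg]Br)C(C)(C)C(=O)C3(C)C)C(=O)Oc2c2[C@@H](C(C)C)[C@H](C3(O[Mg]Br)C(C)(C)C(=O)C3(C)C)C(=O)Oc12 | intermediate
12 | (4S,10S)-3,9-bis[3-(bromomagnesiooxy)-2,2,4-trimethylpent-3-enoyl]-6-hexanoyl-4,10-di(propan-2-yl)-5-(trimethylsilyloxy)-3,4,9,10-tetrahydro-2H,8H-pyrano[2,3-f]chromene-2,8-dione (C3 and C9 epimerisable, left unspecified) | CCCCCC(=O)c1c(O[Si](C)(C)C)c2[C@@H](C(C)C)C(C(=O)C(C)(C)C(O[Mg]Br)=C(C)C)C(=O)Oc2c2[C@@H](C(C)C)C(C(=O)C(C)(C)C(O[Mg]Br)=C(C)C)C(=O)Oc12 | intermediate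
13 | O-trimethylsilyl myrtucommulone F (silyl on one phenol oxygen next to the hexanoyl group; both benzylic centres R) | CCCCCC(=O)c1c(O[Si](C)(C)C)c([C@H](C2=C(O)C(C)(C)C(=O)C(C)(C)C2=O)C(C)C)c(O)c([C@H](C2=C(O)C(C)(C)C(=O)C(C)(C)C2=O)C(C)C)c1O | intermediate
14 | myrtucommulone F, 2,2'-{(5-hexanoyl-2,4,6-trihydroxy-1,3-phenylene)bis[(1R)-2-methylpropane-1,1-diyl]}bis(3-hydroxy-4,4,6,6-tetramethylcyclohex-2-ene-1,5-dione) | CCCCCC(=O)c1c(O)c([C@H](C2=C(O)C(C)(C)C(=O)C(C)(C)C2=O)C(C)C)c(O)c([C@H](C2=C(O)C(C)(C)C(=O)C(C)(C)C2=O)C(C)C)c1O | target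

## Step count

Total steps: 3. Longest linear sequence: 3 (1 → 3 → 6 → 14).

## Steps most likely to fail, with fallbacks

**Step 3 (highest risk).** Weak points:
- The Cu-catalysed addition uses a secondary Grignard reagent and both acceptor carbons have a peri oxygen substituent, so rate and selectivity are uncertain.
- The aldol addition to the hindered dione and the final ring closure have no direct precedent on a lactone enolate.
- The hexanoyl ketone must stay out of both the addition and the base stage.
- Stereochemical purity rests on two catalyst-controlled additions. The meso (R,S) diastereomer is the expected main impurity and must be removed by chromatography; the (S,S) enantiomer is suppressed statistically.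
- The basic stage and the acid work-up are kept short and cold to avoid retro-Michael scrambling and acid-induced cyclodehydration to pyrans.

Fallback: it sets out from bis-enolate 10 and comes back at 14, with the two halves separated and the polarity of the ring synthesis reversed. Quenching 10 with cold aqueous HCl instead of adding 8 gives (4R,10R)-6-hexanoyl-5-hydroxy-4,10-di(propan-2-yl)-3,4,9,10-tetrahydro-2H,8H-pyrano[2,3-f]chromene-2,8-dione F4. Methanolysis of 8 (MeOH, cat. NaOMe) gives methyl 2,2,4-trimethyl-3-oxopentanoate F5. Its lithium enolate (LDA, THF, –78 → 0 °C, excess) attacks the two lactone carbonyls of F4 in a crossed Claisen condensation with phenoxide as leaving group, giving dimethyl (7R,7'R)-7,7'-(5-hexanoyl-2,4,6-trihydroxy-1,3-phenylene)bis(2,2,4,4,8-pentamethyl-3,5-dioxononanoate) F6. LiHMDS in THF then closes both rings by Dieckmann condensation of each CH2–ketone enolate onto its methyl ester, giving 14. The benzylic centres are not enolisable at any stage.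

**Step 1.** Weak points: the second annulation is on a less nucleophilic 5,7-dihydroxycoumarin; a third annulation or the linear isomer may form; 3 is likely to be poorly soluble.

Fallback: it sets out from 1 and comes back at 3, replacing hydroarylation by carbonyl olefination. Vilsmeier–Haack diformylation of 1 (POCl3, DMF) gives 2,4,6-trihydroxybenzene-1,3-dicarbaldehyde F1. Double Wittig reaction with Ph3P=CHCO2Et in N,N-diethylaniline at reflux gives diethyl (2E,2'E)-3,3'-(2,4,6-trihydroxy-1,3-phenylene)bis(prop-2-enoate) F2, which isomerises and lactonises in the same hot solution to 3.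

**Step 2.** Weak point: the Fries rearrangement is on an arene deactivated by two pyranone rings and needs high temperature.

Fallback: it sets out from 1 and comes back at 6, acylating before the ring is deactivated. Friedel–Crafts acylation of 1 with 4 (AlCl3, PhNO2/CH2Cl2) gives 1-(2,4,6-trihydroxyphenyl)hexan-1-one F3. Double annulation of F3 with 2 (ZnCl2, dioxane, 100–110 °C) gives 6: if the first lactone forms on the oxygen para to the acyl group, the second closure can only give the angular isomer 6.

## Further compounds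

F1 | step 1 | 2,4,6-trihydroxybenzene-1,3-dicarbaldehyde | O=Cc1c(O)cc(O)c(C=O)c1O
F2 | step 1 | diethyl (2E,2'E)-3,3'-(2,4,6-trihydroxy-1,3-phenylene)bis(prop-2-enoate) | CCOC(=O)/C=C/c1c(O)cc(O)c(/C=C/C(=O)OCC)c1O
F3 | step 2 | 1-(2,4,6-trihydroxyphenyl)hexan-1-one | CCCCCC(=O)c1c(O)cc(O)cc1O
F4 | step 3 | (4R,10R)-6-hexanoyl-5-hydroxy-4,10-di(propan-2-yl)-3,4,9,10-tetrahydro-2H,8H-pyrano[2,3-f]chromene-2,8-dione | CCCCCC(=O)c1c(O)c2[C@@H](C(C)C)CC(=O)Oc2c2[C@@H](C(C)C)CC(=O)Oc12
F5 | step 3 | methyl 2,2,4-trimethyl-3-oxopentanoate | COC(=O)C(C)(C)C(=O)C(C)C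
F6 | step 3 | dimethyl (7R,7'R)-7,7'-(5-hexanoyl-2,4,6-trihydroxy-1,3-phenylene)bis(2,2,4,4,8-pentamethyl-3,5-dioxononanoate) | CCCCCC(=O)c1c(O)c([C@H](CC(=O)C(C)(C)C(=O)C(C)(C)C(=O)OC)C(C)C)c(O)c([C@H](CC(=O)C(C)(C)C(=O)C(C)(C)C(=O)OC)C(C)C)c1O
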